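One turnover of the catalyst, we assume, spends one reagent, so we count in turnovers per catalyst.

| flask | starting material | reagent | second substrate | catalyst | added ligand | temperature | remark | time |
|---|---|---|---|---|---|---|---|---|
| teal | 1.3 M | 1.4 equiv | 1 equiv | 0.13 mol% | 8.7 mM | 15 °C | run made earlier |  |
| green | 1.3 M | 1 equiv | 1 equiv | 0.065 mol% | 8.7 mM | 28 °C | run made earlier |  |
| north-east | 1.3 M | 1.00 equiv | 1.00 equiv | 0.13 mol% | 8.7 mM | 20 °C |  | 6.0 d |
| south | 1.3 M | 1.00 equiv | 1.00 equiv | 0.13 mol% | 8.7 mM | 35 °C |  | 6.0 d |
- teal (time / d: target / %, starting material / %): 0.417: 54.1, 45.7; 1.25: 59.7, 40.2; 2.00: 59.5, 40.1; 3.00: 58.9, 40.2; 5.00: 59.4, 39.6; 6.00: 59.7, 39.6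
- green (time / d: target / %, starting material / %): 0.500: 35.0, 65.4; 0.833: 35.2, 66.3; 1.67: 34.8, 63.7; 3.00: 35.8, 64.3; 6.00: 36.1, 64.3

(standard deviation of a reading: 0.5 percentage points)
1. the flask that comes out highest in amount of target, in percent of the starting material charged, or "all alike" when all lie within 1.5 percentage points (north-east / south / all alike)
2. target at the end, in percent of the starting material charged, north-east
3. target at the end, in percent of the starting material charged, south


Why do the earlier runs stop? Teal reads flat from 1.25 d, with 40.2% starting material at that reading. Its target reads 459 turnovers, while its reagent charge pays for 1080. Green reads 555 of 1540. Our own reading is that the second substrate, which no reading shows, takes the remaining reagent, 0.803 equiv in teal, and that the runs stop when none is left.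

How does the reagent divide? Let a and b be the fractions left of starting material and second substrate, and let S = ln a / ln b. Teal reads b = 19.7% and S = 0.570. Green, which differs from teal in temperature, reagent and catalyst, reads S = 0.433, lower than teal. Assuming that temperature is what moves S, and taking ln S as straight in it, we estimate 0.513 for north-east and, beyond the runs, 0.374 for south. We carry this S of north-east, the selectivity factor.

What do the flasks give? Their 6.0 d is longer than teal needed, so we reckon their ends. Setting the reagent left at the end to zero, with equal charges of all three, b equals the target fraction and a + b = 1. Solving a = b^S gives 38.6% for north-east and 33.4% for south, so north-east is higher by more than the margin.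

The forecast says all alike, with 57% for north-east and 56% for south, because “the plateau appears set by catalyst loading”.

The flasks give north-east as highest, with 38.4% for north-east and 33.3% for south.

    catalyst + added ligand ⇌ idle complex (K = 68.0 M⁻¹, k = 0.00260 M⁻¹ s⁻¹, Ea = 70.0 kJ mol⁻¹, ΔH = −18.0 kJ mol⁻¹)
    catalyst ⇌ dormant form (K = 0.300, k = 5.50 × 10⁻⁶ s⁻¹, Ea = 97.0 kJ mol⁻¹, ΔH = −34.0 kJ mol⁻¹)
    second substrate + reagent + catalyst → catalyst + second product (k = 0.0790 M⁻² s⁻¹, Ea = 51.0 kJ mol⁻¹)
    starting material + reagent + catalyst → catalyst + target (k = 0.0400 M⁻² s⁻¹, Ea = 35.0 kJ mol⁻¹)
    (constants at 20 °C)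

North-east ends with 0% of its reagent, and its target gives S = 0.506, beside our 0.513. The neighbouring flask is north-east with 1.70 equiv of reagent, more than the 1.00 equiv of north-east. It ends with 0% of its reagent, 24.0% starting material and 76.0% target. Carrying S, b = a^(1/S) puts its second substrate at 6.19%, and the flask holds 5.98%.

All runs are simulated with constants of no real substance, noise included.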